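## Retrosynthetic overview

- The Z-enoate is unmasked last by Lindlar semi-hydrogenation of a 22-membered ynoate lactone, itself closed by Yamaguchi lactonisation of a C21-hydroxy-2-ynoic acid (C1–O bond).
- The ynoic acid comes from a C2–C22 homoallylic silyl ether (ozonolysis, alkyne homologation, CO2). Key C4–C5 bond: Brown asymmetric allylboration of the C5–C22 trans-epoxy aldehyde with an allyl unit, which sets C5.
- The same allylborane, made once from allylmagnesium bromide and (−)-Ipc2BOMe, adds to a four-carbon epoxy aldehyde to form C8–C9 and set C8. Cross-metathesis with (R)-tridec-12-en-2-yl acetate (C21 from (R)-propylene oxide) and hydrogenation then add C11–C22.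
- The C5–C8 core is the Sharpless epoxide of mono-PMB (E)-but-2-ene-1,4-diol (sets C6, C7); its two ends are unveiled and allylated one after the other.
- Ring order: oxirane first (step 5), macrolactone second (step 19).

Assumption: CIML C is taken to be exactly the given SMILES, i.e. (2Z,5S,6R,7R,8S,21R)-6,7-epoxy-5,8-dihydroxydocos-2-en-21-olide; carbons are numbered C1 (lactone carbonyl) to C22 (methyl) throughout. TBS = tert-butyldimethylsilyl, PMB = 4-methoxybenzyl, Ipc = isopinocampheyl.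

## Route

Step 1
Reactants: 1 10-bromodec-1-ene; 2 (R)-propylene oxide
Product: 4 (2R)-tridec-12-en-2-ol, via Grignard reagent 3 (not isolated)
Conditions: Mg, THF, rt → 40 °C; then CuI (10 mol%), 2, −30 → 0 °C; then aq NH4Cl
Reagents that add atoms: none
Why: Copper-catalysed Grignard opening of the epoxide goes by SN2 attack at the unsubstituted CH2, so the stereocentre of (R)-propylene oxide is untouched and becomes C21 (R).

Step 2
Reactants: 4 (2R)-tridec-12-en-2-ol
Product: 5 (2R)-tridec-12-en-2-yl acetate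
Conditions: Ac2O, Et3N, DMAP (cat.), CH2Cl2, 0 °C → rt
Reagents that add atoms: acetic anhydride, CC(=O)OC(C)=O
Why: DMAP-catalysed acylation gives an acetate that survives the metathesis, hydrogenation, oxidation and allylboration steps and is removed later by simple methanolysis.

Step 3
Reactants: 6 but-2-yne-1,4-diol
Product: 7 (2E)-but-2-ene-1,4-diol
Conditions: LiAlH4 (1.5 equiv), THF, 0 °C → reflux; then H2O
Reagents that add atoms: none
Why: Alkoxide-directed trans-hydroalumination of the propargylic alkyne by LiAlH4 and protonolysis on work-up give the E-alkene only.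

Step 4
Reactants: 7 (2E)-but-2-ene-1,4-diol
Product: 8 (2E)-4-[(4-methoxybenzyl)oxy]but-2-en-1-ol
Conditions: NaH (1.0 equiv), 7 (2.5 equiv), 4-methoxybenzyl chloride (1.0 equiv), Bu4NI (cat.), THF/DMF, 0 °C → rt
Reagents that add atoms: 4-methoxybenzyl chloride, COc1ccc(CCl)cc1
Why: Williamson ether synthesis with a deficiency of base on an excess of the symmetrical diol gives mainly the mono-PMB ether, and recovered 7 is recycled.

Step 5
Reactants: 8 (2E)-4-[(4-methoxybenzyl)oxy]but-2-en-1-ol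
Product: 9 [(2R,3R)-3-{[(4-methoxybenzyl)oxy]methyl}oxiran-2-yl]methanol
Conditions: Ti(OiPr)4 (10 mol%), D-(−)-diethyl tartrate (12 mol%), t-BuOOH (2 equiv, in decane), 4 Å MS, CH2Cl2, −20 °C
Reagents that add atoms: tert-butyl hydroperoxide, CC(C)(C)OO
Why: Katsuki–Sharpless asymmetric epoxidation of the primary E-allylic alcohol: with D-(−)-tartrate the titanium-bound peroxide is delivered to the face that gives the (2R,3R)-epoxide, which fixes C6 and C7 of the target.

Step 6
Reactants: 9 epoxy alcohol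
Product: 10 (2S,3R)-3-{[(4-methoxybenzyl)oxy]methyl}oxirane-2-carbaldehyde
Conditions: TEMPO (10 mol%), PhI(OAc)2 (1.2 equiv), CH2Cl2, rt; used crude
Reagents that add atoms: none
Why: Oxoammonium (TEMPO/PhI(OAc)2) oxidation of the primary alcohol stops at the aldehyde under non-basic conditions that leave the trans-epoxide and its configuration intact.

Step 7
Reactants: 11 allylmagnesium bromide
Product: 12 (−)-B-allyldiisopinocampheylborane of the (+)-α-pinene series, as a magnesium-salt-free pentane solution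
Conditions: (−)-Ipc2BOMe (1.0 equiv), 11 (1.0 M in Et2O, 0.95 equiv), Et2O, 0 °C → rt, 1 h; evaporate, take up in pentane, filter off the magnesium salts under Ar; solution assayed by 11B NMR and kept at −20 °C under Ar; made on a scale that serves steps 8 and 14 (a fresh batch is made the same way if the titre has fallen)
Reagents that add atoms: (−)-B-methoxydiisopinocampheylborane, COB([C@@H]1C[C@@H]2C[C@H]([C@H]1C)C2(C)C)[C@@H]1C[C@@H]2C[C@H]([C@H]1C)C2(C)C
Why: Transmetallation of the allyl Grignard reagent onto boron with loss of bromomagnesium methoxide gives the allylborane with both isopinocampheyl groups untouched, and removing the magnesium salts leaves a reagent that holds no free Grignard reagent and so cannot attack the acetate in step 14.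

Step 8
Reactants: 10 epoxy aldehyde; 12 (−)-B-allyldiisopinocampheylborane
Product: 14 (1S)-1-[(2R,3R)-3-{[(4-methoxybenzyl)oxy]methyl}oxiran-2-yl]but-3-en-1-ol, via borinate 13 (not isolated)
Conditions: 12 (1.4 equiv, pentane solution from step 7), Et2O, −78 °C, 3 h; then pH 7 buffer, MeOH, 30% H2O2, 0 °C → rt
Reagents that add atoms: none
Why: Brown asymmetric allylboration (carbonyl allylation) through a closed chair transition state: the (+)-α-pinene-derived Ipc2B reagent delivers allyl to the Si face of the aldehyde, overriding the weak substrate bias, to form the C8–C9 bond and set C8 as S (threo to the epoxide), and the neutral peroxide work-up avoids Payne rearrangement.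

Step 9
Reactants: 14 homoallylic alcohol
Product: 15 tert-butyl{[(1S)-1-[(2S,3R)-3-{[(4-methoxybenzyl)oxy]methyl}oxiran-2-yl]but-3-en-1-yl]oxy}dimethylsilane (TBS ether of 14; the oxirane descriptor changes by CIP priority only)
Conditions: TBSOTf (1.3 equiv), 2,6-lutidine (2.5 equiv), CH2Cl2, −78 °C
Reagents that add atoms: tert-butyldimethylsilyl triflate, CC(C)(C)[Si](C)(C)OS(=O)(=O)C(F)(F)F
Why: Silylation of the hindered secondary alcohol with the silyl triflate and a non-nucleophilic base at low temperature protects C8–OH without opening the epoxide.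

Step 10
Reactants: 15 TBS ether; 5 (2R)-tridec-12-en-2-yl acetate
Product: 16 (2R,15S)-15-(TBSO)-15-[(2S,3R)-3-(PMBOCH2)oxiran-2-yl]pentadec-12-en-2-yl acetate (E/Z mixture)
Conditions: 5 (3 equiv), second-generation Grubbs catalyst RuCl2(=CHPh)(PCy3)(H2IMes) (5 mol%), CH2Cl2, 40 °C
Reagents that add atoms: none
Why: Olefin cross-metathesis of two unhindered terminal alkenes, driven by loss of ethylene and by the excess of the cheaper partner 5, joins the chain fragment to the core, and the E/Z ratio is irrelevant because the alkene is hydrogenated next.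

Step 11
Reactants: 16 cross-metathesis product
Product: 17 (2R,15S)-15-(TBSO)-15-[(2S,3R)-3-(PMBOCH2)oxiran-2-yl]pentadecan-2-yl acetate
Conditions: H2 (1 atm), PtO2 (5 mol%), EtOAc, rt
Reagents that add atoms: none
Why: Heterogeneous hydrogenation over PtO2 saturates the isolated disubstituted alkene while the aliphatic epoxide, the PMB ether and the acetate are left alone.

Step 12
Reactants: 17 saturated PMB ether
Product: 18 (2R,15S)-15-(TBSO)-15-[(2S,3R)-3-(hydroxymethyl)oxiran-2-yl]pentadecan-2-yl acetate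
Conditions: DDQ (1.5 equiv), CH2Cl2/pH 7 buffer (10:1), 0 °C → rt
Reagents that add atoms: none
Why: Oxidative PMB cleavage by DDQ proceeds through the stabilised benzylic cation and its hemiacetal under neutral buffered conditions that spare the TBS ether, acetate and epoxide.

Step 13
Reactants: 18 primary epoxy alcohol
Product: 19 (2R,15S)-15-(TBSO)-15-[(2S,3S)-3-formyloxiran-2-yl]pentadecan-2-yl acetate (C5 aldehyde)
Conditions: TEMPO (10 mol%), PhI(OAc)2 (1.2 equiv), CH2Cl2, rt; used crude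
Reagents that add atoms: none
Why: The same oxoammonium oxidation converts the primary epoxy alcohol into the aldehyde without touching the acetate, silyl ether or epoxide.

Step 14
Reactants: 19 C5–C22 epoxy aldehyde; 12 (−)-B-allyldiisopinocampheylborane
Product: 21 (2R,15S)-15-(TBSO)-15-{(2S,3R)-3-[(1S)-1-hydroxybut-3-en-1-yl]oxiran-2-yl}pentadecan-2-yl acetate, via borinate 20 (not isolated)
Conditions: 12 (1.5 equiv, pentane solution from step 7), Et2O, −78 °C, 3 h; then pH 7 buffer, MeOH, 30% H2O2, 0 °C → rt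
Reagents that add atoms: none
Why: Key fragment union by intermolecular Brown asymmetric allylboration (carbonyl allylation): the chair transition state of the (+)-α-pinene-derived reagent delivers the allyl unit to the Si face of aldehyde 19, forming the C4–C5 bond and setting C5 as S (threo to the epoxide), while the acetate is inert to the salt-free allylborane.

Step 15
Reactants: 21 homoallylic alcohol
Product: 22 (2R,15S)-15-(TBSO)-15-{(2S,3S)-3-[(1S)-1-(TBSO)but-3-en-1-yl]oxiran-2-yl}pentadecan-2-yl acetate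
Conditions: TBSOTf (1.5 equiv), 2,6-lutidine (3 equiv), CH2Cl2, −78 °C
Reagents that add atoms: tert-butyldimethylsilyl triflate, CC(C)(C)[Si](C)(C)OS(=O)(=O)C(F)(F)F
Why: Low-temperature silylation with TBSOTf/2,6-lutidine protects C5–OH so that it cannot lactonise or undergo Payne rearrangement later.

Step 16
Reactants: 22 bis-TBS alkene
Product: 24 (2R,15S)-15-(TBSO)-15-{(2S,3S)-3-[(1S)-1-(TBSO)-3-oxopropyl]oxiran-2-yl}pentadecan-2-yl acetate (C3 aldehyde), via ozonide 23 (not isolated)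
Conditions: O3, CH2Cl2, −78 °C; then PPh3, −78 °C → rt
Reagents that add atoms: ozone, [O-][O+]=O
Why: Ozonolysis of the only alkene with reductive work-up cleaves C2=C3 to the C3 aldehyde, and the β-silyloxy aldehyde is used at once.

Step 17
Reactants: 24 C3 aldehyde
Product: 26 (2R,15S)-15-(TBSO)-15-{(2S,3S)-3-[(1S)-1-(TBSO)but-3-yn-1-yl]oxiran-2-yl}pentadecan-2-ol, via alkynyl acetate 25 (not isolated)
Conditions: dimethyl (1-diazo-2-oxopropyl)phosphonate (1.5 equiv), K2CO3 (3 equiv), MeOH, 0 °C → rt, 16 h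
Reagents that add atoms: dimethyl (1-diazo-2-oxopropyl)phosphonate, CC(=O)C(=[N+]=[N-])P(=O)(OC)OC
Why: Seyferth–Gilbert homologation with the Ohira–Bestmann reagent turns the aldehyde into the terminal alkyne (new carbon = C2), and the same K2CO3/MeOH medium removes the C21 acetate by transesterification.

Step 18
Reactants: 26 hydroxy alkyne
Product: 28 (5S,6S,7S,8S,21R)-5,8-bis(TBSO)-6,7-epoxy-21-hydroxydocos-2-ynoic acid, via dilithio species 27 (not isolated)
Conditions: n-BuLi (2.2 equiv), THF, −78 °C; then CO2 (g), −78 → −20 °C; then 1 M HCl to pH 4, 0 °C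
Reagents that add atoms: carbon dioxide, O=C=O
Why: Two equivalents of n-BuLi form the alkoxide and the lithium acetylide, and carboxylation of the acetylide with CO2 installs C1 as the carboxylic acid.

Step 19
Reactants: 28 hydroxy ynoic acid
Product: 30 (5S,6S,7S,8S,21R)-5,8-bis(TBSO)-6,7-epoxydocos-2-yn-21-olide, via mixed anhydride 29 (not isolated)
Conditions: 2,4,6-trichlorobenzoyl chloride (1.5 equiv), Et3N (2 equiv), THF, rt; then syringe-pump addition to DMAP (5 equiv), toluene (1 mM), rt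
Reagents that add atoms: none
Why: Yamaguchi macrolactonisation: the mixed anhydride is acylated by the C21 hydroxyl under DMAP catalysis at high dilution to close the 22-membered ring with retention at C21, and using the ynoic acid avoids the Z to E isomerisation that an activated Z-enoic acid could suffer.

Step 20
Reactants: 30 bis-TBS ynoate macrolactone
Product: 31 (5S,6R,7R,8S,21R)-6,7-epoxy-5,8-dihydroxydocos-2-yn-21-olide
Conditions: HF·pyridine, pyridine, THF, 0 °C → rt
Reagents that add atoms: none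
Why: Buffered HF·pyridine removes both TBS ethers without opening the epoxide, and it is done at the alkyne stage because a linear 5-hydroxy-2-ynoate cannot translactonise to a six-membered lactone.

Step 21
Reactants: 31 diol ynoate macrolactone
Product: 32 CIML C, (2Z,5S,6R,7R,8S,21R)-6,7-epoxy-5,8-dihydroxydocos-2-en-21-olide
Conditions: H2 (1 atm), Pd/CaCO3 poisoned with Pb(OAc)2 (Lindlar catalyst), quinoline, EtOAc, rt
Reagents that add atoms: none
Why: Lindlar semi-hydrogenation adds H2 syn to the ynoate to give the (2Z)-enoate under neutral conditions, so the sensitive 5-hydroxy Z-enoate is formed last.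

## Compound list

1 | 10-bromodec-1-ene | C=CCCCCCCCCBr | starting material
2 | (R)-propylene oxide, (2R)-2-methyloxirane | C[C@@H]1CO1 | starting material
3 | dec-9-en-1-ylmagnesium bromide | C=CCCCCCCCC[Mg]Br | intermediate
4 | (2R)-tridec-12-en-2-ol | C[C@@H](O)CCCCCCCCCC=C | intermediate
5 | (2R)-tridec-12-en-2-yl acetate | C[C@@H](OC(C)=O)CCCCCCCCCC=C | intermediate
6 | but-2-yne-1,4-diol | OCC#CCO | starting material
7 | (2E)-but-2-ene-1,4-diol | OC/C=C/CO | intermediate
8 | (2E)-4-[(4-methoxybenzyl)oxy]but-2-en-1-ol | OC/C=C/COCc1ccc(OC)cc1 | intermediate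
9 | [(2R,3R)-3-{[(4-methoxybenzyl)oxy]methyl}oxiran-2-yl]methanol | OC[C@H]1O[C@@H]1COCc1ccc(OC)cc1 | intermediate
10 | (2S,3R)-3-{[(4-methoxybenzyl)oxy]methyl}oxirane-2-carbaldehyde | O=C[C@H]1O[C@@H]1COCc1ccc(OC)cc1 | intermediate
11 | allylmagnesium bromide (1.0 M in Et2O) | C=CC[Mg]Br | starting material
12 | (−)-B-allyldiisopinocampheylborane of the (+)-α-pinene series, salt-free pentane solution | C=CCB([C@@H]1C[C@@H]2C[C@H]([C@H]1C)C2(C)C)[C@@H]1C[C@@H]2C[C@H]([C@H]1C)C2(C)C | intermediate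
13 | Ipc2B borinate of alcohol 14 | C=CC[C@H](OB([C@@H]1C[C@@H]2C[C@H]([C@H]1C)C2(C)C)[C@@H]1C[C@@H]2C[C@H]([C@H]1C)C2(C)C)[C@H]1O[C@@H]1COCc1ccc(OC)cc1 | intermediate
14 | (1S)-1-[(2R,3R)-3-{[(4-methoxybenzyl)oxy]methyl}oxiran-2-yl]but-3-en-1-ol | C=CC[C@H](O)[C@H]1O[C@@H]1COCc1ccc(OC)cc1 | intermediate
15 | tert-butyl{[(1S)-1-[(2S,3R)-3-{[(4-methoxybenzyl)oxy]methyl}oxiran-2-yl]but-3-en-1-yl]oxy}dimethylsilane | C=CC[C@H](O[Si](C)(C)C(C)(C)C)[C@H]1O[C@@H]1COCc1ccc(OC)cc1 | intermediate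
16 | (2R,15S)-15-(TBSO)-15-[(2S,3R)-3-(PMBOCH2)oxiran-2-yl]pentadec-12-en-2-yl acetate (12E shown; E/Z mixture) | C[C@@H](OC(C)=O)CCCCCCCCC/C=C/C[C@H](O[Si](C)(C)C(C)(C)C)[C@H]1O[C@@H]1COCc1ccc(OC)cc1 | intermediate
17 | (2R,15S)-15-(TBSO)-15-[(2S,3R)-3-(PMBOCH2)oxiran-2-yl]pentadecan-2-yl acetate | C[C@@H](OC(C)=O)CCCCCCCCCCCC[C@H](O[Si](C)(C)C(C)(C)C)[C@H]1O[C@@H]1COCc1ccc(OC)cc1 | intermediate
18 | (2R,15S)-15-(TBSO)-15-[(2S,3R)-3-(hydroxymethyl)oxiran-2-yl]pentadecan-2-yl acetate | C[C@@H](OC(C)=O)CCCCCCCCCCCC[C@H](O[Si](C)(C)C(C)(C)C)[C@H]1O[C@@H]1CO | intermediate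
19 | (2R,15S)-15-(TBSO)-15-[(2S,3S)-3-formyloxiran-2-yl]pentadecan-2-yl acetate | C[C@@H](OC(C)=O)CCCCCCCCCCCC[C@H](O[Si](C)(C)C(C)(C)C)[C@H]1O[C@@H]1C=O | intermediate
20 | Ipc2B borinate of alcohol 21 | C[C@@H](OC(C)=O)CCCCCCCCCCCC[C@H](O[Si](C)(C)C(C)(C)C)[C@H]1O[C@@H]1[C@@H](OB([C@@H]2C[C@@H]3C[C@H]([C@H]2C)C3(C)C)[C@@H]2C[C@@H]3C[C@H]([C@H]2C)C3(C)C)CC=C | intermediate
21 | (2R,15S)-15-(TBSO)-15-{(2S,3R)-3-[(1S)-1-hydroxybut-3-en-1-yl]oxiran-2-yl}pentadecan-2-yl acetate | C[C@@H](OC(C)=O)CCCCCCCCCCCC[C@H](O[Si](C)(C)C(C)(C)C)[C@H]1O[C@@H]1[C@@H](O)CC=C | intermediate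
22 | (2R,15S)-15-(TBSO)-15-{(2S,3S)-3-[(1S)-1-(TBSO)but-3-en-1-yl]oxiran-2-yl}pentadecan-2-yl acetate | C[C@@H](OC(C)=O)CCCCCCCCCCCC[C@H](O[Si](C)(C)C(C)(C)C)[C@H]1O[C@@H]1[C@@H](O[Si](C)(C)C(C)(C)C)CC=C | intermediate
23 | secondary ozonide (1,2,4-trioxolane) of 22, mixture at the ozonide carbon | C[C@@H](OC(C)=O)CCCCCCCCCCCC[C@H](O[Si](C)(C)C(C)(C)C)[C@H]1O[C@@H]1[C@@H](O[Si](C)(C)C(C)(C)C)CC1OCOO1 | intermediate
24 | (2R,15S)-15-(TBSO)-15-{(2S,3S)-3-[(1S)-1-(TBSO)-3-oxopropyl]oxiran-2-yl}pentadecan-2-yl acetate | C[C@@H](OC(C)=O)CCCCCCCCCCCC[C@H](O[Si](C)(C)C(C)(C)C)[C@H]1O[C@@H]1[C@@H](O[Si](C)(C)C(C)(C)C)CC=O | intermediate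
25 | (2R,15S)-15-(TBSO)-15-{(2S,3S)-3-[(1S)-1-(TBSO)but-3-yn-1-yl]oxiran-2-yl}pentadecan-2-yl acetate | C[C@@H](OC(C)=O)CCCCCCCCCCCC[C@H](O[Si](C)(C)C(C)(C)C)[C@H]1O[C@@H]1[C@@H](O[Si](C)(C)C(C)(C)C)CC#C | intermediate
26 | (2R,15S)-15-(TBSO)-15-{(2S,3S)-3-[(1S)-1-(TBSO)but-3-yn-1-yl]oxiran-2-yl}pentadecan-2-ol | C[C@@H](O)CCCCCCCCCCCC[C@H](O[Si](C)(C)C(C)(C)C)[C@H]1O[C@@H]1[C@@H](O[Si](C)(C)C(C)(C)C)CC#C | intermediate
27 | dilithio derivative of 26 (lithium alkoxide, lithium acetylide) | C[C@@H](O[Li])CCCCCCCCCCCC[C@H](O[Si](C)(C)C(C)(C)C)[C@H]1O[C@@H]1[C@@H](O[Si](C)(C)C(C)(C)C)CC#C[Li] | intermediate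
28 | (5S,6S,7S,8S,21R)-5,8-bis(TBSO)-6,7-epoxy-21-hydroxydocos-2-ynoic acid | C[C@@H](O)CCCCCCCCCCCC[C@H](O[Si](C)(C)C(C)(C)C)[C@H]1O[C@@H]1[C@@H](O[Si](C)(C)C(C)(C)C)CC#CC(=O)O | intermediate
29 | mixed anhydride of 28 with 2,4,6-trichlorobenzoic acid | C[C@@H](O)CCCCCCCCCCCC[C@H](O[Si](C)(C)C(C)(C)C)[C@H]1O[C@@H]1[C@@H](O[Si](C)(C)C(C)(C)C)CC#CC(=O)OC(=O)c1c(Cl)cc(Cl)cc1Cl | intermediate
30 | (5S,6S,7S,8S,21R)-5,8-bis(TBSO)-6,7-epoxydocos-2-yn-21-olide | C[C@@H]1CCCCCCCCCCCC[C@H](O[Si](C)(C)C(C)(C)C)[C@H]2O[C@@H]2[C@@H](O[Si](C)(C)C(C)(C)C)CC#CC(=O)O1 | intermediate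
31 | (5S,6R,7R,8S,21R)-6,7-epoxy-5,8-dihydroxydocos-2-yn-21-olide | C[C@@H]1CCCCCCCCCCCC[C@H](O)[C@H]2O[C@@H]2[C@@H](O)CC#CC(=O)O1 | intermediate
32 | CIML C, (2Z,5S,6R,7R,8S,21R)-6,7-epoxy-5,8-dihydroxydocos-2-en-21-olide | C[C@@H]1CCCCCCCCCCCC[C@H](O)[C@H]2O[C@@H]2[C@@H](O)C/C=C\C(=O)O1 | target

## Step count and risk

Total: 21 steps. Longest linear sequence: 18 steps (steps 3–6 and 8–21, from 6 to 32). The chain fragment (steps 1–2) enters at step 10, and the allylborane (step 7) enters at steps 8 and 14.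

The three steps most likely to fail:

Step 14. The allylborane has to work against the intrinsic (erythro) preference of the trans-epoxy aldehyde, so the threo:erythro ratio may be modest. The fallback sets out from 19 and lets reagent and substrate cooperate. Allylmagnesium bromide 11 and (+)-Ipc2BOMe (the (−)-α-pinene series) give the enantiomeric allylborane F1. F1 adds to 19 through the borinate F2 to give the erythro (5R)-homoallylic alcohol F3. Mitsunobu inversion with chloroacetic acid (PPh3, DIAD, toluene, 0 °C) gives the (5S)-chloroacetate F4. Brief methanolysis (K2CO3 cat., MeOH, −20 °C) removes the chloroacetate but not the C21 acetate, and the route is rejoined at 21.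

Step 17. The β-silyloxy aldehyde may eliminate under base, or the in-flask acetate methanolysis may be incomplete. The fallback sets out from 24 and makes the alkyne by dibromo-olefination and elimination instead. CBr4, PPh3 and Zn dust in CH2Cl2 at 0 °C give the 1,1-dibromoalkene acetate F5. K2CO3 in MeOH gives the dibromoalkene alcohol F6. n-BuLi (3.3 equiv) in THF at −78 °C converts F6 directly into the dilithio species 27, which is carboxylated with CO2 as in step 18, so the route is rejoined at 28.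

Step 19. Closing a 22-membered ring through an activated ynoic acid risks oligomers and DMAP addition to the activated ynoate. The fallback closes the ring by C=C bond formation instead of C–O bond formation and sets out from 22. K2CO3 in MeOH gives the C21 alcohol F7. Bis(2,2,2-trifluoroethyl)phosphonoacetic acid, EDC·HCl and DMAP give the phosphonoacetate F8. Ozonolysis (O3, then PPh3) through the ozonide F9 gives the phosphonate aldehyde F10. Intramolecular Still–Gennari olefination (K2CO3, 18-crown-6, toluene, 1 mM, rt) gives the bis-TBS (2Z)-macrolactone F11. Buffered HF·pyridine/pyridine/THF at 0 °C then removes both silyl groups, and this branch comes back to the route at the target 32.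

## Further compounds

F1 | step 14 | B-allyldiisopinocampheylborane of the (−)-α-pinene series (not isolated) | C=CCB([C@H]1C[C@H]2C[C@@H]([C@@H]1C)C2(C)C)[C@H]1C[C@H]2C[C@@H]([C@@H]1C)C2(C)C
F2 | step 14 | Ipc2B borinate of F3 (not isolated) | C[C@@H](OC(C)=O)CCCCCCCCCCCC[C@H](O[Si](C)(C)C(C)(C)C)[C@H]1O[C@@H]1[C@H](OB([C@H]2C[C@H]3C[C@@H]([C@@H]2C)C3(C)C)[C@H]2C[C@H]3C[C@@H]([C@@H]2C)C3(C)C)CC=C
F3 | step 14 | (5R)-epimer of 21 (erythro homoallylic alcohol) | C[C@@H](OC(C)=O)CCCCCCCCCCCC[C@H](O[Si](C)(C)C(C)(C)C)[C@H]1O[C@@H]1[C@H](O)CC=C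
F4 | step 14 | (5S)-chloroacetate of 21 | C[C@@H](OC(C)=O)CCCCCCCCCCCC[C@H](O[Si](C)(C)C(C)(C)C)[C@H]1O[C@@H]1[C@@H](OC(=O)CCl)CC=C
F5 | step 17 | 1,1-dibromoalkene from 24 (C21 acetate) | C[C@@H](OC(C)=O)CCCCCCCCCCCC[C@H](O[Si](C)(C)C(C)(C)C)[C@H]1O[C@@H]1[C@@H](O[Si](C)(C)C(C)(C)C)CC=C(Br)Br
F6 | step 17 | 1,1-dibromoalkene with free C21 hydroxyl | C[C@@H](O)CCCCCCCCCCCC[C@H](O[Si](C)(C)C(C)(C)C)[C@H]1O[C@@H]1[C@@H](O[Si](C)(C)C(C)(C)C)CC=C(Br)Br
F7 | step 19 | C21 alcohol from 22 | C[C@@H](O)CCCCCCCCCCCC[C@H](O[Si](C)(C)C(C)(C)C)[C@H]1O[C@@H]1[C@@H](O[Si](C)(C)C(C)(C)C)CC=C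
F8 | step 19 | C21 bis(2,2,2-trifluoroethyl)phosphonoacetate of F7 | C[C@@H](OC(=O)CP(=O)(OCC(F)(F)F)OCC(F)(F)F)CCCCCCCCCCCC[C@H](O[Si](C)(C)C(C)(C)C)[C@H]1O[C@@H]1[C@@H](O[Si](C)(C)C(C)(C)C)CC=C
F9 | step 19 | secondary ozonide of F8 (not isolated) | C[C@@H](OC(=O)CP(=O)(OCC(F)(F)F)OCC(F)(F)F)CCCCCCCCCCCC[C@H](O[Si](C)(C)C(C)(C)C)[C@H]1O[C@@H]1[C@@H](O[Si](C)(C)C(C)(C)C)CC1OCOO1
F10 | step 19 | phosphonate aldehyde (C3 aldehyde, C21 phosphonoacetate) | C[C@@H](OC(=O)CP(=O)(OCC(F)(F)F)OCC(F)(F)F)CCCCCCCCCCCC[C@H](O[Si](C)(C)C(C)(C)C)[C@H]1O[C@@H]1[C@@H](O[Si](C)(C)C(C)(C)C)CC=O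
F11 | step 19 | bis-TBS ether of the target, (2Z)-macrolactone | C[C@@H]1CCCCCCCCCCCC[C@H](O[Si](C)(C)C(C)(C)C)[C@H]2O[C@@H]2[C@@H](O[Si](C)(C)C(C)(C)C)C/C=C\C(=O)O1
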